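The data are calculated for substances that don't exist; the scatter is artificial.

Every part of the Z charged stands at any moment as Z, as Q or as lost material, so the lost fraction is what remains after the fractions of Q and Z are taken from the whole.

the same everywhere: Z 0.096 M
- epsilon: E 0.028 mol%; temperature −30 °C; run made earlier
- eta: E 0.044 mol%; temperature 0 °C; run made earlier
- dusk: E 0.02 mol%; temperature 0 °C; time 50 h
- autumn: E 0.02 mol%; temperature 25 °C; time 50 h
- winter: E 0.02 mol%; temperature −25 °C; time 50 h
- spring: E 0.02 mol%; at 25 °C until 40 h, from then on at −25 °C; time 50 h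

| run | time / h | Q / % | Z / % |
|---|---|---|---|
| epsilon | 12.0 | 5.6 | 94.4 |
| epsilon | 40.0 | 19.0 | 80.3 |
| epsilon | 72.0 | 32.5 | 64.0 |
| epsilon | 120 | 52.2 | 41.3 |
| epsilon | 192 | 71.3 | 17.3 |
| epsilon | 240 | 77.6 | 9.2 |
| epsilon | 288 | 81.5 | 4.1 |
| eta | 5.00 | 37.5 | 55.4 |
| eta | 8.00 | 53.9 | 31.7 |
| eta | 12.0 | 68.1 | 12.7 |
| eta | 15.0 | 72.6 | 5.9 |
| eta | 25.0 | 76.3 | 0 |
| eta | 40.0 | 77.1 | 0 |
| eta | 60.0 | 77.0 | 0 |

(standard deviation of a reading: 0.3 percentage points)

1. which flask leads in amount of Q, in percent of the Z charged ("all alike" within 1.5 percentage points) (dusk / autumn / winter / spring / all alike)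
2. how much Q is there at the end, in percent of the Z charged: dusk
3. how much Q is there at the end, in percent of the Z charged: autumn
4. how much Q is there at the end, in percent of the Z charged: winter
5. how much Q is there at the end, in percent of the Z charged: spring

- what was read earlier has a scatter of 0.3 percentage points, one standard deviation

E turns Z into Q, and in the eta run Q stays near 77.0% after Z reads 0%, so this reckoning takes the split as kept once Z has gone. The quantity to carry is the loss ratio W, the lost fraction over the Q fraction once Z has gone, the inverse of a selectivity. The end fraction of Q is the reciprocal of one plus W. The readings of eta give W = 0.299, and the last reading of epsilon, with Z still at 4.1%, gives 0.177 so far.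

Two extreme versions can be reckoned in logarithms. If the loss runs without E, W is taken to go roughly as the reciprocal of the loading. Dusk then stands 0.342 decades above eta, with W = 0.657 and Q at 60.3%. Its 50 h count as 22.7 h of eta, where Z read 5.9% at 15.0 h, so dusk is reckoned close to its end. Loading-corrected W climbs 0.424 decades from epsilon to eta. On a scale of reciprocal absolute temperature, that puts autumn 0.288 decades above dusk, with W = 1.28 and Q at 43.9%.

If the loss rides on E as the making does, W ignores the loading. Dusk then keeps eta's 77.0%, and autumn, 0.155 decades higher, gets 70.1%. A loss leaning partly on E lands between these versions, and the two runs cannot place it, as E and temperature changed together. This reckoning commits to the E-free end, as a choice that the two runs do not test.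

The forecast names dusk as leader, with dusk 66%, autumn 54%, winter 25% and spring 54%, which puts dusk and autumn above this reckoning. Its stated doubt is “If this loss is uncatalysed, less E hurts yield”.

The flasks give dusk 61.2%, autumn 45.4%, winter 25.1% and spring 45.4%, so dusk leads.

    Z + E → Q + E, rate k1*[Z]*[E]/(1 + ([Z]/Km1) + ([Z]/Ksi1)^2) (0.180 M, 0.0850 M, k = 28000 M⁻¹ h⁻¹, Ea = 44.0 kJ mol⁻¹)
    E → J (k = 4.50 × 10⁻⁴ h⁻¹, Ea = 288 kJ mol⁻¹)
    E → L (k = 1.70 × 10⁻⁴ h⁻¹, Ea = 117 kJ mol⁻¹)
    Z + Q → G (k = 5.80 M⁻¹ h⁻¹, Ea = 63.0 kJ mol⁻¹)
    (constants at 25 °C)

Autumn ends with W = 1.20 against the 1.28 reckoned, while the forecast stood 8.6 percentage points above the flask. Winter at 50 h still holds Z at 71.4%, so it has no end value of W yet. The same flask left until 500 h is its neighbour. The reckoning from eta by loading and temperature gives it W = 0.296 and Q at 77.2%. That flask holds Z at 0.0546% and Q at 77.7%.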